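**Remark (assumption):** the target has no stereocentre and no stereogenic axis, so it is achiral. The constitution is the only structural requirement and no enantiocontrol is needed.

## Retrosynthetic overview

1. Target 9 ⇐ catechol lactam 8 by threefold electrophilic bromination of the only three ring C–H positions (last step); 8 ⇐ dimethyl ether 6 by ether cleavage.
2. Lactam 6 ⇐ N-allyl-N-(3,4-dimethoxybenzyl)formamide 5 by cutting the lactam C2(=O)–C3H2 bond: intramolecular hydrocarbamoylation, formyl C–H across the allyl C=C.
3. Enabling feature: the pyrrolidin-2-one ring (N1, C2=O, C3H2, C4H2, C5H2) has no substituent on C3–C5, so it is a constitutional isomer of an N-allyl formamide. C5–C4–C3 is the allyl group and C2 is the formyl carbon.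
4. Formamide 5 ⇐ 3,4-dimethoxybenzaldehyde 1 + allylamine 2 (reductive amination) + ethyl formate. The lactam is the only ring formed (step 3); the arene is bought.

Key step: step 3

## Route

Step 1
Reactants: 1 3,4-dimethoxybenzaldehyde; 2 allylamine (prop-2-en-1-amine)
Product: 4 N-(3,4-dimethoxybenzyl)prop-2-en-1-amine, via N-allyl aldimine 3 (not isolated)
Conditions: 2 (1.2 equiv), MgSO4, MeOH, rt; then NaBH4, 0 °C → rt
Reagents that add atoms: none
Why: Reductive amination via the preformed aldimine; NaBH4 reduces C=N but not the isolated terminal alkene or the aryl ethers, and preforming the imine should suppress double benzylation.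

Step 2
Reactants: 4 N-(3,4-dimethoxybenzyl)prop-2-en-1-amine
Product: 5 N-allyl-N-(3,4-dimethoxybenzyl)formamide
Conditions: HCO2Et (solvent), 70–80 °C, sealed tube
Reagents that add atoms: ethyl formate, CCOC=O
Why: N-formylation by aminolysis of a formate ester; the unhindered secondary amine is the only nucleophile and the product is a tertiary formamide with no N–H.

Step 3
Reactants: 5 N-allyl-N-(3,4-dimethoxybenzyl)formamide
Product: 6 1-(3,4-dimethoxybenzyl)pyrrolidin-2-one
Conditions: Ru3(CO)12 (5 mol%), Bu4NI (15 mol%), DMSO/PhMe, 140 °C, Ar, sealed tube
Reagents that add atoms: none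
Why: Iodide-modified ruthenium carbonyl should insert into the formyl C–H bond of 5 to give a carbamoyl(hydrido)ruthenium species, the vinyl group should insert into Ru–H with ruthenium on the terminal carbon, and C(acyl)–C(sp3) reductive elimination from the six-membered azaruthenacycle should form the C2–C3 bond and release the catalyst. The closest known reaction type is the ruthenium-catalysed intramolecular hydrocarbamoylation of N-allyl formamides to pyrrolidin-2-ones, related to Ni/Lewis-acid formamide C–H additions to alkenes. The pyrrolidinone ring is closed in a formal 5-endo-trig sense, carbonyl carbon to terminal alkene carbon, which the metallacycle makes feasible where a direct ionic or radical attack would not be. No stereocentre is formed. The step needs regioselectivity for the terminal carbon (γ-lactam rather than 3-methyl-β-lactam) and must outrun double-bond migration to the enamide and decarbonylation of the formamide; the unhindered monosubstituted vinyl group places ruthenium on its terminus and the strain of the four-membered alternative disfavours the other regiochemistry. Chemoselectivity is secured by running the step before any C–Br bond exists, so that the formyl C–H and the alkene are the only bonds open to the low-valent metal.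

Step 4
Reactants: 6 1-(3,4-dimethoxybenzyl)pyrrolidin-2-one
Product: 8 1-(3,4-dihydroxybenzyl)pyrrolidin-2-one, via cyclic aryl bromoborate 7 (not isolated)
Conditions: BBr3 (3 equiv), CH2Cl2, −78 → 0 °C; then ice/H2O, work-up under N2
Reagents that add atoms: boron tribromide, BrB(Br)Br (B and Br are held only in intermediate 7; nothing from it remains in 8)
Why: Lewis-acid cleavage of aryl methyl ethers (bromide attacks the O-methyl of the boron-complexed ether) followed by hydrolysis of the catechol borate; N-(alkoxybenzyl) amides are known to survive this reagent at low temperature, and the extra equivalent allows for complexation by the lactam carbonyl.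

Step 5
Reactants: 8 1-(3,4-dihydroxybenzyl)pyrrolidin-2-one
Product: 9 1-[(2,3,6-tribromo-4,5-dihydroxyphenyl)methyl]pyrrolidin-2-one (target)
Conditions: Br2 (3.3 equiv, slow addition), AcOH, 10 °C → rt, dark; then aq. NaHSO3
Reagents that add atoms: bromine, BrBr
Why: Threefold electrophilic aromatic bromination; each of the three ring C–H positions is ortho or para to a hydroxyl and there is no fourth position, so exhaustive substitution can give only one constitution, and the bisulfite quench should return any o-quinone to the catechol.

## Compound list

1 | 3,4-dimethoxybenzaldehyde | COc1ccc(C=O)cc1OC | starting material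
2 | allylamine (prop-2-en-1-amine) | C=CCN | starting material
3 | (E)-N-allyl-1-(3,4-dimethoxyphenyl)methanimine | COc1ccc(/C=N/CC=C)cc1OC | intermediate (not isolated)
4 | N-(3,4-dimethoxybenzyl)prop-2-en-1-amine | COc1ccc(CNCC=C)cc1OC | intermediate
5 | N-allyl-N-(3,4-dimethoxybenzyl)formamide | COc1ccc(CN(CC=C)C=O)cc1OC | intermediate
6 | 1-(3,4-dimethoxybenzyl)pyrrolidin-2-one | COc1ccc(CN2CCCC2=O)cc1OC | intermediate
7 | 1-[(2-bromo-1,3,2-benzodioxaborol-5-yl)methyl]pyrrolidin-2-one | O=C1CCCN1Cc1ccc2OB(Br)Oc2c1 | intermediate (not isolated)
8 | 1-(3,4-dihydroxybenzyl)pyrrolidin-2-one | O=C1CCCN1Cc1ccc(O)c(O)c1 | intermediate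
9 | 1-[(2,3,6-tribromo-4,5-dihydroxyphenyl)methyl]pyrrolidin-2-one | O=C1CCCN1Cc1c(Br)c(O)c(O)c(Br)c1Br | target

## Summary

Total step count: 5. Longest linear sequence: 5 steps.

## Steps most likely to fail

**Step 3 (key step).** Ruthenium-hydride-mediated migration of the allyl double bond to the N-propenyl (enamide) isomer, and decarbonylation of the formamide, could outpace the C–C bond-forming reductive elimination. The fallback sets out from 1 and comes back at 6. Direct reductive amination of 1 with methyl 4-aminobutanoate hydrochloride (Et3N, NaBH(OAc)3, DCE, rt) should pass through methyl 4-{[(E)-(3,4-dimethoxyphenyl)methylidene]amino}butanoate F1 to methyl 4-[(3,4-dimethoxybenzyl)amino]butanoate F2. Heating F2 (PhMe, reflux) should lactamise it to 6 with loss of methanol. The ring is then closed at the N1–C2 amide bond by classical chemistry.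

**Step 5.** Oxidation of the electron-rich catechol to the o-quinone, and ipso attack of bromine at the ring carbon para to the 4-hydroxyl with loss of the lactam-bearing side chain, could compete with substitution. The fallback sets out from 6 and comes back at 9, and reverses the order of halogenation and deprotection. Treating 6 with excess Br2 and catalytic Fe powder (CHCl3/AcOH, warm) should give 1-(2,3,6-tribromo-4,5-dimethoxybenzyl)pyrrolidin-2-one F3; with no free phenol, neither quinone nor quinone-methide pathways are open. BBr3 in CH2Cl2 followed by water should then convert F3, through 1-[(2,4,6,7-tetrabromo-1,3,2-benzodioxaborol-5-yl)methyl]pyrrolidin-2-one F4, into 9.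

**Step 4.** Lewis-acid-induced heterolysis of the benzylic C–N bond could occur, with the veratryl group on the BBr3-complexed lactam behaving like an acid-labile dimethoxybenzyl group. Cleavage could also stall because the lactam carbonyl sequesters the reagent. The fallback sets out from 2 and comes back at 8, and changes the protecting group to one removed under neutral conditions. Purchased 3,4-bis(benzyloxy)benzaldehyde F5 and 2, under the conditions of step 1, should give (E)-N-allyl-1-[3,4-bis(benzyloxy)phenyl]methanimine F6 and then N-[3,4-bis(benzyloxy)benzyl]prop-2-en-1-amine F7. The conditions of step 2 should give N-allyl-N-[3,4-bis(benzyloxy)benzyl]formamide F8, and those of step 3 should give 1-[3,4-bis(benzyloxy)benzyl]pyrrolidin-2-one F9. Hydrogenolysis of F9 (H2, Pd/C, EtOAc/MeOH, rt) should then give 8; the N-benzyl lactam bond is not expected to cleave under these mild conditions.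

## Further compounds

F1 | step 3 | methyl 4-{[(E)-(3,4-dimethoxyphenyl)methylidene]amino}butanoate | COC(=O)CCC/N=C/c1ccc(OC)c(OC)c1
F2 | step 3 | methyl 4-[(3,4-dimethoxybenzyl)amino]butanoate | COC(=O)CCCNCc1ccc(OC)c(OC)c1
F3 | step 5 | 1-(2,3,6-tribromo-4,5-dimethoxybenzyl)pyrrolidin-2-one | O=C1CCCN1Cc1c(Br)c(OC)c(OC)c(Br)c1Br
F4 | step 5 | 1-[(2,4,6,7-tetrabromo-1,3,2-benzodioxaborol-5-yl)methyl]pyrrolidin-2-one | O=C1CCCN1Cc1c(Br)c2OB(Br)Oc2c(Br)c1Br
F5 | step 4 | 3,4-bis(benzyloxy)benzaldehyde (purchased) | O=Cc1ccc(OCc2ccccc2)c(OCc2ccccc2)c1
F6 | step 4 | (E)-N-allyl-1-[3,4-bis(benzyloxy)phenyl]methanimine | C=CC/N=C/c1ccc(OCc2ccccc2)c(OCc2ccccc2)c1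
F7 | step 4 | N-[3,4-bis(benzyloxy)benzyl]prop-2-en-1-amine | C=CCNCc1ccc(OCc2ccccc2)c(OCc2ccccc2)c1
F8 | step 4 | N-allyl-N-[3,4-bis(benzyloxy)benzyl]formamide | C=CCN(C=O)Cc1ccc(OCc2ccccc2)c(OCc2ccccc2)c1
F9 | step 4 | 1-[3,4-bis(benzyloxy)benzyl]pyrrolidin-2-one | O=C1CCCN1Cc1ccc(OCc2ccccc2)c(OCc2ccccc2)c1
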